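A small charge at a time is how noon receives its partner and midnight its substrate, while autumn has everything together from the start.

| flask | substrate | partner | remark | time |
|---|---|---|---|---|
| Tuesday's | 0.36 M | 0.36 M | run made earlier |  |
| Wednesday's | 0.36 M | 0.50 M | run made earlier |  |
| Sunday's | 0.36 M | 0.79 M | run made earlier |  |
| Friday's | 0.72 M | 0.36 M | run made earlier |  |
| autumn | 0.36 M | 0.360 M | everything together at the start | 80 min |
| noon | 0.36 M | 0.360 M (fed, over 15 min) | all else is in the flask from the start; the feed brings no volume worth counting | 80 min |
| midnight | 0.36 M (fed, over 15 min) | 0.360 M | all else is in the flask from the start; the feed brings no volume worth counting | 80 min |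

| run | time / min | target / % | substrate / % |
|---|---|---|---|
| Tuesday's | 3.00 | 69.1 | 27.6 |
| Tuesday's | 10.0 | 87.1 | 9.2 |
| Tuesday's | 15.0 | 90.7 | 5.9 |
| Tuesday's | 25.0 | 93.0 | 2.8 |
| Tuesday's | 40.0 | 94.2 | 1.3 |
| Tuesday's | 50.0 | 94.6 | 1.0 |
| Wednesday's | 8.00 | 95.0 | 2.3 |
| Wednesday's | 15.0 | 97.3 | 0.3 |
| Wednesday's | 25.0 | 98.6 | 0 |
| Wednesday's | 30.0 | 97.9 | 0 |
| Wednesday's | 40.0 | 97.9 | 0 |
| Wednesday's | 50.0 | 97.9 | 0.4 |
| Sunday's | 4.00 | 97.5 | 1.3 |
| Sunday's | 6.00 | 98.0 | 0 |
| Sunday's | 10.0 | 99.3 | 0.1 |
| Sunday's | 20.0 | 97.9 | 0 |
| Sunday's | 30.0 | 99.0 | 0 |
| Sunday's | 50.0 | 98.5 | 0.2 |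
| Friday's | 10.0 | 50.0 | 32.7 |
| Friday's | 20.0 | 50.2 | 27.6 |
| Friday's | 30.0 | 50.2 | 23.3 |
| Friday's | 40.0 | 50.1 | 18.5 |
| Friday's | 50.0 | 50.8 | 16.4 |

(scatter of a reading: 0.5 percentage points)

- a reading or a percentage of target counts all its forms, free or not

- the best flask by amount of target, in percent of the substrate charged; "all alike" if 1.5 percentage points covers them all (autumn / noon / midnight / all alike)
- amount of target at the end, in percent of the substrate charged, autumn
- amount of target at the end, in percent of the substrate charged, noon
- amount of target at the end, in percent of the substrate charged, midnight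

With equal charges the second-order rate integrates in closed form: the fraction of substrate left is one over one plus time over a lifetime of the charge. Tuesday's first reading, 27.6% at 3.00 min, gives a lifetime of 1.14 min. On Friday partner is the limiting reagent: target stays between 50.0% and 50.8%, while substrate falls from 32.7% at 10.0 min to 16.4% at 50.0 min. Taken as second order in substrate, that fall gives a self-loss time of 26.3 min at 0.36 M, far longer than the lifetime. Their ratio, the selectivity factor as read from these runs, is 4.35%, and Tuesday's last readings leave 4.40% unaccounted.

A bench rule says equal charges give equal yield however they go in, which puts autumn, noon and midnight near 95.7%. Its border is the dosing number, feed time over lifetime of the charge, 13.1. Here the feed is far longer, so this reckoning takes noon's partner as used while it arrives and noon's substrate as falling straight from its charge to zero over the feed. The square of a straight fall integrates to a third. The loss is the selectivity factor times the dosing number over three, 19.0%. This reckoning gives noon 81.0% and autumn 95.7%, and midnight, whose substrate trails its partner during the feed, should beat autumn.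

The forecast names midnight, with 95.2% for autumn (94.5% to 96%), 82% for noon (78% to 86%) and 96.8% for midnight (95.5% to 98%), holding that “Noon starves substrate of partner”. Its autumn and noon figures differ from the reckoning above, which lies inside both its ranges.

The flasks end at 95.5% for autumn, 81.1% for noon and 97.1% for midnight, with crystals counted within target, so midnight is best and the forecast stands.

    substrate + partner → target (k = 0.0357 M⁻¹ s⁻¹)
    2 substrate → side product (k = 8.68 × 10⁻⁴ M⁻¹ s⁻¹)
    crystals ⇌ target, rate k3*(cs3 - [target]) while solid is left; crystals form when [target] > cs3 (solubility = 0.160 M, k = 0.00855 s⁻¹)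

Noon's feed of 15 min runs far longer than autumn's half-life of substrate by the main step alone, 0.90 min, and noon ends with side product at 18.9%, beside 19.0% from the dosing number. At the end of its feed noon still holds substrate at 12.8% and partner at 31.5% of its own charge, where the straight fall had none. Cut to 1.50 min, the same feed has a dosing number of 1.31, and noon then ends at 93.5% of target, against autumn's 95.5%.

All runs were computed with constants of no real substance.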